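The impurity is charged in less than the free catalyst, 32 µM against 38 µM, and we build on that comparison. We assume that each impurity takes one catalyst for good. The part of the catalyst beyond the impurity's reach is then a catalyst floor, the free catalyst charged minus the impurity charged: 6.00 µM.

- blue: left-handed substrate 20 mM; right-handed substrate 20 mM; reagent 60 mM; free catalyst 38 µM; impurity 32 µM; the very flask that is asked about, followed so far
- flask: left-handed substrate 20 mM; reagent 60.0 mM; free catalyst 38 µM; impurity 32 µM; right-handed substrate 20 mM; time 6.0 d

- blue (time / h: left-handed product / %, right-handed product / %, left-handed substrate / %): 2.50: 3.5, 5.9, 47.1; 5.00: 5.8, 10.1, 43.5; 12.0: 12.0, 18.8, 38.2; 30.0: 21.0, 30.9, 29.2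

(standard deviation of a reading: 0.3 percentage points)

- free catalyst is single-handed; left-handed substrate and right-handed substrate are mirror images of each other, charged as a racemate, each of them at the stated concentration
- the numbers in the tables scatter by 0.3 percentage points (one standard deviation)
- an excess is below zero if the other one leads

- excess of left-handed product over right-handed product in the product at 8.0 h
- excess of left-handed product over right-handed product in the product at 6.0 d
- part of the left-handed substrate and right-handed substrate charged together that has reacted at 6.0 d

The blue run is the start of this same flask, so we draw the curve from it, counting one reagent per product. The first slope of the products together reads 1.50 mM/h, so, averaged over that first interval, each catalyst charged turns over 39.6 /h. Between 12.0 h and 30.0 h the slope reads 0.469 mM/h, which is lower. It still stands above the 0.238 mM/h that the floor gives at full reagent, so we place the knee at the last reading, where c(reagent) is 39.2 mM.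

Beyond the knee we take the tail as pseudo-first-order in reagent, with constant 0.00396 /h. Over the remaining 114 h, we reckon c(reagent) down to 25.0 mM, which is our estimate of 87.5% reacted. The substrates together, 40.0 mM, are the limiting reagent, so the highest level the charges allow the curve is complete conversion. We reckon no excess of our own.

The forecast gives −24.5%, −11% and 80%, and says: “Uncertainty is large because the deactivation law is assumed.” Our conversion stands above its figure.

The flask gives −24.6%, −7.63% and 88.0%.

    reagent + free catalyst → spent catalyst B (k = 0.00650 /M/min)
    reagent + catalyst intermediate B → free catalyst + right-handed product (k = 9.30 /M/min)
    free catalyst + left-handed substrate ⇌ catalyst intermediate A (K = 360 /M, k = 290 /M/min)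
    free catalyst + impurity → spent catalyst A (k = 470 /M/min)
    reagent → decomposition product (k = 2.70 × 10⁻⁶ /min)
    reagent + catalyst intermediate A → free catalyst + left-handed product (k = 25.0 /M/min)
    free catalyst + right-handed substrate ⇌ catalyst intermediate B (K = 1600 /M, k = 540 /M/min)

In the flask, spent catalyst A reads 83.8% at 6.00 d, against the 84.2% of the charge that lies above the floor. The neighbour charged with 36 mM of reagent has the same floor. There spent catalyst A reads 81.5% at 6.00 d, with 3.22% of the impurity's charge still present. The same tail, scaled to that charge, reckons 52.5% reacted, and that neighbour stands at 63.5%.

Readings and results come from a simulation for substances that don't exist.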